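**Remarks before the route.** Read atom by atom, the cyclisation precursor 19 and its product 20 carry the same configuration at C5, C8, C9 and C10 as both halves of 37, and the olefin geometries of 19 (Z at C8=C9, E at C10=C1) are the ones the folding needs. No structure had to be corrected. The precursor keeps C3 as a methyl ester on purpose: its five-membered O-attack on C10 is reversible, whereas a second tert-butyl ester there would lactonise for good. What is changed is the fate of that ester. It is not carried to the end but exchanged at a base-stable stage (steps 17 and 18), and the C2/C3 pair of the vinyl half is joined to the other half as its cyclic anhydride. C13 is set by two opposite-face epoxidations of one allylic alcohol, which is judged safer than additions to a C13 oxocarbenium ion.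

## Structural features

The target is an ester-linked pair of 2,3-seco-labdanes of the 8,13-epoxy type. In each half a cyclohexane ring B (C5 to C10) is fused through C8–C9 to a tetrahydropyran ring C (O, C8, C9, C11, C12, C13). Ring A is absent; what remains of it is a C1–C2 acetic acid arm on C10 and a C4(CH3)2–C3 carboxyl arm on C5. The halves differ only at C13 to C15: one carries vinyl and methyl at C13 (13R), the primed one carries methyl and an (R)-CH(OH)–CH2O unit at C13′ in the opposite spatial sense (13′S), and C2 of the vinyl half is esterified with O15′. Each ring B holds four contiguous stereocentres, C5 (tertiary), C10 (all-carbon quaternary), C9 (tertiary) and C8 (tertiary ether), next to the fully substituted ether carbon C13. In the ring B chair the two carboxyl arms are equatorial, the C10 and C8 methyls are 1,3-diaxial, C9–H is cis to the C10 methyl and the C11 chain is axial, so the B/C fusion is cis. This is the C9-epimeric pattern that the usual all-E polyene folding does not give. The fragile points are the primary interunit ester beside the free 14′-hydroxyl (hydrolysis, acyl shift) and the tertiary allylic ether at C13; with four carboxyl groups of which three end free, no basic hydrolysis is possible once the halves are joined. The key step uses the fact that the cis C8–O/C9–C11 pair is the stereochemical image of a Z C8=C9 alkene. Anti addition of C10 (to C9) and of the C13 carboxyl oxygen (to C8) closes ring B and ring C together, with C10 entering as the β-carbon of an enal whose carbonyl becomes C2.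

## Logic of the disconnections

37 to 36: the O–allyl bonds of the C2′ and C3′ esters are cut. These two acids must be masked during the union, and a palladium-catalysed allyl transfer is neutral. The forward step must leave the interunit ester and the vinyl group alone.

36 to 33 and 35: the C2–O15′ ester bond is cut. The acyl donor 33 is the cyclic anhydride of C2 and C3, so C3 needs no protecting group and appears as the free acid in the same step. The forward step must attack the C2 carbonyl, not the C3 carbonyl, and must use the primary, not the secondary, hydroxyl of 35.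

33 to 32, 31, 30 and 29: the anhydride C–O bond, the two allyl ester bonds and the C14=C15 double bond are traced back to the diol 29. This puts the vinyl half on the same track as the primed half. The forward steps are a diol-to-alkene conversion, deallylation and dehydration, none of which touches a stereocentre.

29 and 35 to 27: in each, the O8–C13 bond is cut, via the epoxy alcohols 28 and 34. The two C13 epimers thereby become the two diastereomeric epoxides of one E-allylic alcohol. The forward steps need reagent-controlled epoxidation and ring closure at the tertiary epoxide carbon with clean inversion.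

27 to 26, 25 and 23: the ester groups are exchanged, then the C13–CH3 and C14–C15 bonds are cut. A terminal alkyne is the simplest precursor of an E-trisubstituted allylic alcohol. The forward carbometalation must be syn and must tolerate an acid, an ester and a tertiary alcohol.

23 to 22, 21 and 20: C14 is removed and C13 returns to the lactone carbonyl; C2 returns to the aldehyde. The forward reduction must stop at the lactol and spare the C3 ester.

20 to 19: the C9–C10 and C8–O bonds are cut. Two rings and three stereocentres are removed at once, leaving an acyclic dienal with a single stereocentre. The forward step must control C10, C9 and C8 from C5 and the Z olefin.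

19 to 17 and 16: the C10=C1 bond is cut (formyl olefination of a methyl ketone), and the C10 carbonyl is traced to a vinyl group. The forward steps must not epimerise C5.

16 to 14 and 15: the C4–C5 bond is cut. One catalytic step then sets C5 and brings in the quaternary C4 with C3. The forward step must be branched-selective and enantioselective with a fully substituted nucleophile.

14 to 13, 12, 10 and 11: the carbonate and the C5=C10 double bond (labdane numbering) are cut, giving an aldehyde and a two-carbon phosphonate. The E geometry is required for the allylation.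

10 to 8, 5 and 6, then to 3, 2 and 1: the C11–C12 bond and the terminal isopropylidene are cut. 1 supplies the Z trisubstituted alkene, and its allylic acetate makes oxidation of the distal alkene regioselective. The epoxide then serves as a masked aldehyde during the alkylation.

## Other disconnections considered

Alternative 1: The cut is made inside a ring A that the target no longer has. The anhydride C2–O–C3 of A2 is traced to the C2–C3 bond of the tricyclic ring A 2,3-diketone A1. In the forward direction a peracid adds to one carbonyl of A1 and acyl migration to oxygen (Baeyer–Villiger oxidation of a 1,2-diketone) gives the seven-membered anhydride A2.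
- In its favour: C5 and C10 would be set inside a rigid decalin by classical means, and the oxidation is textbook chemistry. A2 is the same compound as 33, so on structure the two plans meet in one acyl donor. Alternative 1 reaches it without the ester exchange and deallylation of steps 17, 18 and 22; on that point it is the better plan.
- Against it here: a ring must be built, oxidised at C2 and C3 and then broken. The cis B/C fusion with C9–H cis to the C10 methyl still has to be made, and ring A does not help with it. The peracid must spare the vinyl group. The primed half would need its anhydride opened and masked again.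
- Comparison: mechanistically the oxidation is at least as certain as the new cyclisation of the chosen plan. In step economy the alternative forms and breaks more C–C bonds and should be longer.

Alternative 2: The cut is at C8–C9 and C5–C10. In the forward direction the E-enal A3 and the diene A4 combine in a [4+2] cycloaddition under a chiral oxazaborolidinium Lewis acid to give the ring B enone A5.
- In its favour: suprafacial addition turns the E geometry of A3 directly into the cis relation of C9–H and the C10 substituent, with no cationic intermediate, and the catalyst sets the absolute configuration. The C13′ and C14′ centres are already in the side chain. It rests entirely on known chemistry; on mechanistic certainty it is the better plan.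
- Against it here: A5 lacks C5 and C8 as stereocentres. It still needs the C4 unit at C5, methyl and oxygen at C8 with closure of ring C, removal of the C7 ketone and reduction of the formyl group to methyl. The trisubstituted enal is a slow dienophile, and the silyl ether and acetonide must survive a strong Lewis acid.
- Comparison: the chosen key step sets three of the four ring B centres and both rings at once. Alternative 2 sets two centres and one ring, and its step count after the key step should be clearly higher.

Alternative 3: The C1–C10 bond and the C2–O15′ bond are cut together. In the forward direction the diazoketone A6 loses nitrogen under a silver salt or light, C10 shifts to C1 with retention, and the ketene is taken up by the primary hydroxyl of 35 to give the triallyl ester A7.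
- In its favour: the acyl carbon is unambiguous, so the regiochemical question of the anhydride opening does not arise; on that point it is the better plan. The conditions are neutral, and the final deallylation is the same as in the chosen route (equal).
- Against it here: it needs a carboxyl group directly on the quaternary C10, one carbon short of what the enal cyclisation delivers. A diazoketone from so hindered an acid forms slowly. The ketene can dimerise or take the secondary hydroxyl when the alcohol is not in excess. C3 must be carried as an allyl ester.
- Comparison: it solves only the union and leaves the ring problem open. In step economy it adds a degradation or a special construction before the homologation and is at best equal in length.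

Key step: step 12

Assumption: the (Ra,R,R) enantiomer of the phosphoramidite L, O,O′-(1,1′-binaphthalene-2,2′-diyl) N,N-bis(1-phenylethyl)phosphoramidite, is taken to direct the nucleophile to the face of the allyl ligand that gives (S)-C5; if the sense proves opposite, the mirror-image ligand is used with nothing else changed.

## Route

Step 1
Reactants: 1 neryl acetate
Product: 2 6,7-epoxyneryl acetate, (2Z)-5-(3,3-dimethyloxiran-2-yl)-3-methylpent-2-en-1-yl acetate (racemic at the oxirane CH)
Conditions: mCPBA (1.0 equiv), CH2Cl2, 0 °C
Reagents that add atoms: 3-chloroperoxybenzoic acid (mCPBA), OOC(=O)c1cccc(Cl)c1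
Why: Prilezhaev epoxidation; the 2,3-alkene is deactivated by the allylic acetate, so the distal trisubstituted alkene should react first. The new oxirane centre is destroyed in step 5 and needs no control.

Step 2
Reactants: 2 6,7-epoxyneryl acetate
Product: 3 6,7-epoxynerol, (2Z)-5-(3,3-dimethyloxiran-2-yl)-3-methylpent-2-en-1-ol
Conditions: K2CO3 (0.2 equiv), MeOH, 0 °C → rt
Reagents that add atoms: none
Why: Base-catalysed methanolysis of the acetate (transesterification); epoxide and Z alkene are inert to methoxide at this temperature.

Step 3
Reactants: 3 6,7-epoxynerol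
Product: 5 3-[(3Z)-5-bromo-3-methylpent-3-en-1-yl]-2,2-dimethyloxirane, via allylic mesylate 4 (not isolated)
Conditions: MsCl, Et3N, THF, −40 °C; then LiBr, THF, 0 °C
Reagents that add atoms: lithium bromide, [Li+].[Br-]; methanesulfonyl chloride, CS(=O)(=O)Cl (its atoms stay only in 4)
Why: Sulfonylation followed by direct SN2 displacement at the primary allylic carbon; at low temperature there should be no allylic shift and no loss of Z geometry, and the epoxide tolerates neutral bromide.

Step 4
Reactants: 5 epoxy allylic bromide; 6 tert-butyl acetate
Product: 8 tert-butyl (4Z)-7-(3,3-dimethyloxiran-2-yl)-5-methylhept-4-enoate, via lithium enolate 7 (not isolated)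
Conditions: LiN(iPr)2, THF, −78 °C; then 5, DMPU, −78 → −30 °C
Reagents that add atoms: none
Why: C-Alkylation of an ester enolate (SN2) with a primary allylic bromide forms C11–C12; the tert-butyl ester suppresses self-condensation and the epoxide is inert at this temperature.

Step 5
Reactants: 8 epoxy tert-butyl ester
Product: 10 tert-butyl (4Z)-5-methyl-8-oxooct-4-enoate, via vicinal diol 9 (not isolated)
Conditions: H5IO6 (1.2 equiv), THF/H2O, 0 °C
Reagents that add atoms: water, O (taken up in 9 at the tertiary carbon; that oxygen leaves with acetone)
Why: Acid-mediated hydration of the epoxide and Malaprade glycol cleavage in one flask; the Z alkene and the tert-butyl ester do not react with periodic acid.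

Step 6
Reactants: 10 aldehyde; 11 triethyl phosphonoacetate
Product: 12 10-tert-butyl 1-ethyl (2E,6Z)-6-methyldeca-2,6-dienedioate
Conditions: NaH, THF, 0 °C → rt
Reagents that add atoms: none
Why: Horner–Wadsworth–Emmons olefination; the stabilised phosphonate anion should give the E enoate and brings in C10 and C20.

Step 7
Reactants: 12 E-enoate
Product: 13 tert-butyl (4Z,8E)-10-hydroxy-5-methyldeca-4,8-dienoate
Conditions: iBu2AlH (2.1 equiv), CH2Cl2, −78 °C; aq. potassium sodium tartrate
Reagents that add atoms: none
Why: 1,2-Reduction of the conjugated ethyl ester by a dialkylaluminium hydride; the bulky tert-butyl ester is much slower at −78 °C and the hydride is limited to what the ethyl ester needs.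

Step 8
Reactants: 13 allylic alcohol
Product: 14 tert-butyl (4Z,8E)-10-[(methoxycarbonyl)oxy]-5-methyldeca-4,8-dienoate
Conditions: ClCO2Me, pyridine, CH2Cl2, 0 °C
Reagents that add atoms: methyl chloroformate, COC(=O)Cl
Why: O-Acylation of the primary alcohol gives the linear E allylic methyl carbonate, the standard electrophile for iridium-catalysed substitution.

Step 9
Reactants: 14 allylic carbonate; 15 1-methoxy-2-methyl-1-(trimethylsilyloxy)prop-1-ene
Product: 16 10-tert-butyl 1-methyl (3S,6Z)-3-ethenyl-2,2,6-trimethyldec-6-enedioate
Conditions: [Ir(cod)Cl]2 (2 mol%), (Ra,R,R)-L (4 mol%), n-PrNH2 (pre-activation), Bu4N[Ph3SiF2] (10 mol%), THF, rt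
Reagents that add atoms: none
Why: Iridium-catalysed allylic substitution: the cyclometalated Ir–phosphoramidite complex ionises the carbonate to an (η3-allyl)iridium species and the ester enolate released from 15 attacks the substituted terminus, giving the branched product with the quaternary C4. The ligand shields one face of the allyl unit and should set (S)-C5; the reaction type is known for silyl ketene acetals of α,α-disubstituted esters.

Step 10
Reactants: 16 vinyl diester
Product: 17 10-tert-butyl 1-methyl (3R,6Z)-3-acetyl-2,2,6-trimethyldec-6-enedioate
Conditions: PdCl2 (10 mol%), CuCl (1 equiv), O2 (1 atm), DMF/H2O 7:1, rt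
Reagents that add atoms: water, O (the ketone oxygen; O2 is the terminal oxidant)
Why: Wacker–Tsuji oxidation: hydroxypalladation of the only monosubstituted alkene at its internal carbon gives the C10 methyl ketone. The trisubstituted alkene does not react and the medium is not basic, so C5 should keep its configuration (the descriptor changes to R by priority only).

Step 11
Reactants: 17 methyl ketone
Product: 19 10-tert-butyl 1-methyl (3S,6Z)-2,2,6-trimethyl-3-[(2E)-4-oxobut-2-en-2-yl]dec-6-enedioate, via unsaturated aldimine 18 (not isolated)
Conditions: tBuN=CHCH2SiMe3, LiN(iPr)2, THF, −78 → 0 °C; then aq. oxalic acid, rt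
Reagents that add atoms: N-tert-butyl-2-(trimethylsilyl)ethan-1-imine, CC(C)(C)N=CC[Si](C)(C)C; water, O
Why: Peterson-type formyl olefination: the α-silyl aza-enolate adds to the ketone, loss of Me3SiOLi gives the 1-azadiene 18 and mild acid hydrolysis releases the enal. The formyl group should settle trans to the branched C5 (E), and any enolisation should occur at the methyl group, not at hindered C5.

Step 12
Reactants: 19 Z,E-dienal tert-butyl ester
Product: 20 methyl 2-[(4aR,5R,6S,8aS)-5,8a-dimethyl-2-oxo-5-(2-oxoethyl)octahydro-2H-chromen-6-yl]-2-methylpropanoate (cis-fused δ-lactone aldehyde; labdane numbering 5S,8S,9R,10R)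
Conditions: EtAlCl2 (3 equiv), CH2Cl2, −78 → −30 °C; aq. potassium sodium tartrate
Reagents that add atoms: none
Why: Proposed new method: EtAlCl2 binds the enal oxygen of 19 and makes C10 electrophilic; the C8=C9 alkene attacks through C9 in a chair with the C4 arm on C5 equatorial, and the tertiary C8 cation is taken anti by the carbonyl oxygen of the tert-butyl ester, whose tert-butyl group leaves as 2-methylpropene while the released proton quenches the aluminium enolate to the C2 aldehyde. The closest known reaction types are Lewis-acid cation–olefin cyclisations started by an enone or enal and polyene cyclisations ended by a tert-butyl ester as a lactone; joining the two on one substrate is the new element. Ring B closes in a six-membered mode that is endo for the nucleophilic C8=C9 alkene and exo for the C10=C1 acceptor, and ring C closes as a six-membered lactone by attack of the C13 carbonyl oxygen on C8. C10 is set by allylic 1,3-strain about C5–C10, which holds C5–H in the enal plane so that C9 arrives from the C6 face and the C10 methyl ends axial and trans to C5–H. C9 is set by the Z geometry inherited from 1, which places C11 axial and C9–H cis to the C10 methyl. C8 is set by anti addition across the alkene, and the axial C11 tether can reach only the equatorial site of C8, which gives the cis fusion. The step needs C–C attack to win over O-attack by the C3 ester (a methyl ester, whose addition to C10 is reversible) and lactone capture to win over collapse of the enolate onto C8 (the exo-placed enolate cannot reach it) and over proton loss (the ester carbonyl sits beside the cation). Excess EtAlCl2 also removes adventitious protons, so a Brønsted-acid cyclisation of the isolated alkene should not compete.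

Step 13
Reactants: 20 lactone aldehyde
Product: 21 2-[(4aR,5R,6S,8aS)-6-(1-methoxy-2-methyl-1-oxopropan-2-yl)-5,8a-dimethyl-2-oxooctahydro-2H-chromen-5-yl]acetic acid
Conditions: NaClO2, NaH2PO4, 2-methyl-2-butene, t-BuOH/H2O, rt
Reagents that add atoms: sodium chlorite, [Na+].[O-]Cl=O
Why: Pinnick oxidation of the aldehyde to the C2 acid; the alkene scavenger removes HOCl, and lactone and ester are untouched.

Step 14
Reactants: 21 lactone acid
Product: 22 lactol of 21 (2-hydroxy-chromane, both anomers; ring stereocentres as in 20)
Conditions: iBu2AlH (2.3 equiv), CH2Cl2, −78 °C; aq. potassium sodium tartrate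
Reagents that add atoms: none
Why: The hydride reagent first turns the acid into an aluminium carboxylate that resists reduction at −78 °C, then reduces the δ-lactone to the stable aluminium hemiacetal; the C3 ester next to quaternary C4 is much slower. The anomeric centre is of no consequence.

Step 15
Reactants: 22 lactol acid
Product: 23 2-[2-(but-3-yn-1-yl)-3-hydroxy-6-(1-methoxy-2-methyl-1-oxopropan-2-yl)-1,3-dimethylcyclohexyl]acetic acid (C5, C8, C9, C10 as in 20)
Conditions: MeC(O)C(N2)P(O)(OMe)2, K2CO3, MeOH, 0 °C → rt
Reagents that add atoms: dimethyl (1-diazo-2-oxopropyl)phosphonate, CC(=O)C(=[N+]=[N-])P(=O)(OC)OC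
Why: Seyferth–Gilbert homologation in its Ohira–Bestmann form: the ring-opened hydroxy aldehyde reacts with the diazomethylphosphonate anion made in situ and gives the terminal alkyne (C13≡C14); only base-stable groups are present.

Step 16
Reactants: 23 alkyne hydroxy acid
Product: 25 2-[3-hydroxy-2-[(3E)-5-hydroxy-3-methylpent-3-en-1-yl]-6-(1-methoxy-2-methyl-1-oxopropan-2-yl)-1,3-dimethylcyclohexyl]acetic acid, via alkenyldimethylalane 24 (not isolated)
Conditions: AlMe3 (5 equiv), Cp2ZrCl2 (0.3 equiv), H2O (1 equiv), CH2Cl2, −20 °C → rt; then (CH2O)n, THF, 0 °C → rt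
Reagents that add atoms: trimethylaluminium, C[Al](C)C; formaldehyde (as paraformaldehyde), C=O
Why: Zirconium-catalysed carboalumination (Negishi): syn addition of Me–Al across the terminal alkyne puts methyl on C13 and aluminium on C14, and the alkenylalane adds to formaldehyde with retention, which should give the E trisubstituted allylic alcohol. The hydroxyl and the acid travel as aluminium salts.

Step 17
Reactants: 25 allylic alcohol acid ester
Product: 26 2-{2-(carboxymethyl)-4-hydroxy-3-[(3E)-5-hydroxy-3-methylpent-3-en-1-yl]-2,4-dimethylcyclohexyl}-2-methylpropanoic acid (diacid)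
Conditions: KOH, EtOH/H2O, 90 °C; then aq. HCl to pH 3, 0 °C
Reagents that add atoms: potassium hydroxide, [K+].[OH-]
Why: Saponification of the hindered C3 methyl ester under forcing conditions; it is placed here because the molecule holds only base-stable groups (alcohols, alkene, carboxylate).

Step 18
Reactants: 26 diacid
Product: 27 diallyl ester of 26 (allyl esters at C2 and C3; E-allylic alcohol and C8 hydroxyl free)
Conditions: allyl bromide, Cs2CO3, DMF, rt
Reagents that add atoms: allyl bromide, C=CCBr
Why: SN2 O-alkylation of the caesium carboxylates; carbonate does not deprotonate the alcohols, so only the two acids should be allylated.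

Step 19
Reactants: 27 diallyl ester allylic alcohol
Product: 29 (13R,14S)-8,13-epoxy-14,15-diol diallyl ester (pyran diol of the vinyl series), via epoxy alcohol 28 (not isolated)
Conditions: Ti(OiPr)4, L-(+)-DET, t-BuOOH, 4 Å MS, CH2Cl2, −20 °C; work-up; then CSA (0.1 equiv), CH2Cl2, 0 °C
Reagents that add atoms: tert-butyl hydroperoxide, CC(C)(C)OO
Why: Sharpless asymmetric epoxidation: with the L-(+)-tartrate the allylic alcohol should be epoxidised under reagent control to the (13S,14S)-epoxide 28. Acid then triggers six-membered (exo) opening at the tertiary carbon C13 by the C8 hydroxyl with inversion, which fixes 13R; C14 is removed later.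

Step 20
Reactants: 29 pyran diol (vinyl series)
Product: 30 cyclic 14,15-thionocarbonate of 29
Conditions: 1,1′-thiocarbonyldiimidazole, DMAP (cat.), toluene, 80 °C
Reagents that add atoms: 1,1′-thiocarbonyldiimidazole, S=C(n1ccnc1)n1ccnc1
Why: Cyclic thionocarbonate formation from the 1,2-diol, the first half of the Corey–Winter olefination.

Step 21
Reactants: 30 thionocarbonate
Product: 31 (13R)-8,13-epoxy-14-ene diallyl ester (vinyl pyran)
Conditions: 1,3-dimethyl-2-phenyl-1,3,2-diazaphospholidine (3 equiv), THF, 40 °C
Reagents that add atoms: none
Why: Corey–Winter fragmentation: the trivalent phosphorus reagent takes the sulfur and the resulting carbene loses CO2 to give the terminal alkene; at 40 °C the allyl esters and the tertiary allylic ether should survive.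

Step 22
Reactants: 31 vinyl pyran diallyl ester
Product: 32 vinyl pyran 2,3-diacid
Conditions: Pd(PPh3)4 (5 mol%), morpholine (10 equiv), THF, rt; pH 3 work-up
Reagents that add atoms: none
Why: Tsuji–Trost deallylation: zerovalent palladium ionises the allyl esters and morpholine takes the allyl group. The tertiary allylic ether at C13 should not ionise because an alkoxide is a poor leaving group.

Step 23
Reactants: 32 vinyl pyran diacid
Product: 33 seven-membered 2,3-seco-anhydride of the vinyl half
Conditions: DCC (1.05 equiv), CH2Cl2 (high dilution), 0 °C → rt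
Reagents that add atoms: none
Why: Carbodiimide dehydration: the less hindered C2 acid is activated as the O-acylisourea and the C3 carboxyl closes the anhydride, helped by the gem-dimethyl group and by the trans-diequatorial placement of the two arms on ring B.

Step 24
Reactants: 27 diallyl ester allylic alcohol
Product: 35 (13S,14R)-8,13-epoxy-14,15-diol diallyl ester (primed diol), via epoxy alcohol 34 (not isolated)
Conditions: Ti(OiPr)4, D-(−)-DET, t-BuOOH, 4 Å MS, CH2Cl2, −20 °C; work-up; then CSA (0.1 equiv), CH2Cl2, 0 °C
Reagents that add atoms: tert-butyl hydroperoxide, CC(C)(C)OO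
Why: Sharpless asymmetric epoxidation with the D-(−)-tartrate should give the (13R,14R)-epoxide 34. Opening at C13 by the C8 hydroxyl with inversion sets 13′S, and C14′ keeps the R configuration given by the epoxidation.

Step 25
Reactants: 33 seco-anhydride; 35 primed diol diallyl ester
Product: 36 diallyl ester of the target (C2–O15′ ester formed, C3 acid and 14′-hydroxyl free)
Conditions: DMAP (0.2 equiv), iPr2NEt, CH2Cl2, 0 °C → rt
Reagents that add atoms: none
Why: DMAP-catalysed alcoholysis of a cyclic anhydride (acyl transfer): the primary C15′ hydroxyl should attack the C2 carbonyl, which has a methylene neighbour, and not the C3 carbonyl next to quaternary C4. The secondary C14′ hydroxyl beside quaternary C13′ stays free, and the C3 acid is released in the same step.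

Step 26
Reactants: 36 diallyl ester of the target
Product: 37 CNP0271961.3
Conditions: Pd(PPh3)4 (5 mol%), morpholine (10 equiv), THF, rt; pH 3 work-up
Reagents that add atoms: none
Why: Tsuji–Trost deallylation under neutral, non-hydrolytic conditions, so the interunit ester, the vinyl group and the free 14′-hydroxyl should be preserved.

## Compound list

1 | neryl acetate, (2Z)-3,7-dimethylocta-2,6-dien-1-yl acetate | CC(C)=CCC/C(C)=C\COC(C)=O | starting material
2 | (2Z)-5-(3,3-dimethyloxiran-2-yl)-3-methylpent-2-en-1-yl acetate (racemic oxirane) | CC1(C)OC1CC/C(C)=C\COC(C)=O | intermediate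
3 | (2Z)-5-(3,3-dimethyloxiran-2-yl)-3-methylpent-2-en-1-ol | CC1(C)OC1CC/C(C)=C\CO | intermediate
4 | (2Z)-5-(3,3-dimethyloxiran-2-yl)-3-methylpent-2-en-1-yl methanesulfonate | CC1(C)OC1CC/C(C)=C\COS(C)(=O)=O | intermediate
5 | 3-[(3Z)-5-bromo-3-methylpent-3-en-1-yl]-2,2-dimethyloxirane | CC1(C)OC1CC/C(C)=C\CBr | intermediate
6 | tert-butyl acetate | CC(=O)OC(C)(C)C | starting material
7 | lithium 1-tert-butoxyethen-1-olate (enolate of 6) | [Li+].C=C([O-])OC(C)(C)C | intermediate
8 | tert-butyl (4Z)-7-(3,3-dimethyloxiran-2-yl)-5-methylhept-4-enoate | CC1(C)OC1CC/C(C)=C\CCC(=O)OC(C)(C)C | intermediate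
9 | tert-butyl (4Z)-8,9-dihydroxy-5,9-dimethyldec-4-enoate | CC(C)(O)C(O)CC/C(C)=C\CCC(=O)OC(C)(C)C | intermediate
10 | tert-butyl (4Z)-5-methyl-8-oxooct-4-enoate | O=CCC/C(C)=C\CCC(=O)OC(C)(C)C | intermediate
11 | triethyl phosphonoacetate | CCOC(=O)CP(=O)(OCC)OCC | starting material
12 | 10-tert-butyl 1-ethyl (2E,6Z)-6-methyldeca-2,6-dienedioate | CCOC(=O)/C=C/CC/C(C)=C\CCC(=O)OC(C)(C)C | intermediate
13 | tert-butyl (4Z,8E)-10-hydroxy-5-methyldeca-4,8-dienoate | OC/C=C/CC/C(C)=C\CCC(=O)OC(C)(C)C | intermediate
14 | tert-butyl (4Z,8E)-10-[(methoxycarbonyl)oxy]-5-methyldeca-4,8-dienoate | COC(=O)OC/C=C/CC/C(C)=C\CCC(=O)OC(C)(C)C | intermediate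
15 | 1-methoxy-2-methyl-1-(trimethylsilyloxy)prop-1-ene | COC(=C(C)C)O[Si](C)(C)C | starting material
16 | 10-tert-butyl 1-methyl (3S,6Z)-3-ethenyl-2,2,6-trimethyldec-6-enedioate | C=C[C@@H](C(C)(C)C(=O)OC)CC/C(C)=C\CCC(=O)OC(C)(C)C | intermediate
17 | 10-tert-butyl 1-methyl (3R,6Z)-3-acetyl-2,2,6-trimethyldec-6-enedioate | CC(=O)[C@@H](C(C)(C)C(=O)OC)CC/C(C)=C\CCC(=O)OC(C)(C)C | intermediate
18 | N-tert-butyl (E)-aldimine of 19 | CC(C)(C)/N=C/C=C(\C)[C@@H](C(C)(C)C(=O)OC)CC/C(C)=C\CCC(=O)OC(C)(C)C | intermediate
19 | 10-tert-butyl 1-methyl (3S,6Z)-2,2,6-trimethyl-3-[(2E)-4-oxobut-2-en-2-yl]dec-6-enedioate | O=C/C=C(\C)[C@@H](C(C)(C)C(=O)OC)CC/C(C)=C\CCC(=O)OC(C)(C)C | intermediate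
20 | methyl 2-[(4aR,5R,6S,8aS)-5,8a-dimethyl-2-oxo-5-(2-oxoethyl)octahydro-2H-chromen-6-yl]-2-methylpropanoate | O=C1CC[C@@H]2[C@](C)(CC=O)[C@@H](C(C)(C)C(=O)OC)CC[C@]2(C)O1 | intermediate
21 | 2-[(4aR,5R,6S,8aS)-6-(1-methoxy-2-methyl-1-oxopropan-2-yl)-5,8a-dimethyl-2-oxooctahydro-2H-chromen-5-yl]acetic acid | O=C1CC[C@@H]2[C@](C)(CC(=O)O)[C@@H](C(C)(C)C(=O)OC)CC[C@]2(C)O1 | intermediate
22 | lactol of 21 (2-hydroxy, both anomers) | OC1CC[C@@H]2[C@](C)(CC(=O)O)[C@@H](C(C)(C)C(=O)OC)CC[C@]2(C)O1 | intermediate
23 | 2-[2-(but-3-yn-1-yl)-3-hydroxy-6-(1-methoxy-2-methyl-1-oxopropan-2-yl)-1,3-dimethylcyclohexyl]acetic acid (ring centres as in 20) | C#CCC[C@@H]1[C@](C)(CC(=O)O)[C@@H](C(C)(C)C(=O)OC)CC[C@]1(C)O | intermediate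
24 | (E)-alkenyldimethylalane from 23 (acid and hydroxyl as dimethylaluminium salts) | C[Al](C)/C=C(\C)CC[C@@H]1[C@](C)(CC(=O)O[Al](C)C)[C@@H](C(C)(C)C(=O)OC)CC[C@]1(C)O[Al](C)C | intermediate
25 | 2-[3-hydroxy-2-[(3E)-5-hydroxy-3-methylpent-3-en-1-yl]-6-(1-methoxy-2-methyl-1-oxopropan-2-yl)-1,3-dimethylcyclohexyl]acetic acid | OC/C=C(\C)CC[C@@H]1[C@](C)(CC(=O)O)[C@@H](C(C)(C)C(=O)OC)CC[C@]1(C)O | intermediate
26 | 2-{2-(carboxymethyl)-4-hydroxy-3-[(3E)-5-hydroxy-3-methylpent-3-en-1-yl]-2,4-dimethylcyclohexyl}-2-methylpropanoic acid | OC/C=C(\C)CC[C@@H]1[C@](C)(CC(=O)O)[C@@H](C(C)(C)C(=O)O)CC[C@]1(C)O | intermediate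
27 | diallyl ester of 26 | OC/C=C(\C)CC[C@@H]1[C@](C)(CC(=O)OCC=C)[C@@H](C(C)(C)C(=O)OCC=C)CC[C@]1(C)O | intermediate
28 | (13S,14S)-13,14-epoxide of 27 | OC[C@@H]1O[C@@]1(C)CC[C@@H]2[C@](C)(CC(=O)OCC=C)[C@@H](C(C)(C)C(=O)OCC=C)CC[C@]2(C)O | intermediate
29 | (13R,14S)-8,13-epoxy-14,15-diol diallyl ester (vinyl series) | OC[C@H](O)[C@@]1(C)CC[C@@H]2[C@](C)(CC(=O)OCC=C)[C@@H](C(C)(C)C(=O)OCC=C)CC[C@]2(C)O1 | intermediate
30 | cyclic 14,15-thionocarbonate of 29 | S=C1OC[C@H](O1)[C@@]2(C)CC[C@@H]3[C@](C)(CC(=O)OCC=C)[C@@H](C(C)(C)C(=O)OCC=C)CC[C@]3(C)O2 | intermediate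
31 | (13R)-8,13-epoxy-14-ene diallyl ester (vinyl pyran) | C=C[C@@]1(C)CC[C@@H]2[C@](C)(CC(=O)OCC=C)[C@@H](C(C)(C)C(=O)OCC=C)CC[C@]2(C)O1 | intermediate
32 | vinyl pyran 2,3-diacid | C=C[C@@]1(C)CC[C@@H]2[C@](C)(CC(=O)O)[C@@H](C(C)(C)C(=O)O)CC[C@]2(C)O1 | intermediate
33 | seven-membered 2,3-seco-anhydride of the vinyl half | C=C[C@@]1(C)CC[C@@H]2[C@]3(C)CC(=O)OC(=O)C(C)(C)[C@H]3CC[C@]2(C)O1 | intermediate
34 | (13R,14R)-13,14-epoxide of 27 | OC[C@H]1O[C@]1(C)CC[C@@H]2[C@](C)(CC(=O)OCC=C)[C@@H](C(C)(C)C(=O)OCC=C)CC[C@]2(C)O | intermediate
35 | (13S,14R)-8,13-epoxy-14,15-diol diallyl ester (primed diol) | OC[C@@H](O)[C@]1(C)CC[C@@H]2[C@](C)(CC(=O)OCC=C)[C@@H](C(C)(C)C(=O)OCC=C)CC[C@]2(C)O1 | intermediate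
36 | 2′,3′-diallyl ester of the target | C=C[C@@]1(C)CC[C@@H]2[C@](C)(CC(=O)OC[C@@H](O)[C@]3(C)CC[C@@H]4[C@](C)(CC(=O)OCC=C)[C@@H](C(C)(C)C(=O)OCC=C)CC[C@]4(C)O3)[C@@H](C(C)(C)C(=O)O)CC[C@]2(C)O1 | intermediate
37 | CNP0271961.3 | C=C[C@@]1(C)CC[C@@H]2[C@](C)(CC(=O)OC[C@@H](O)[C@]3(C)CC[C@@H]4[C@](C)(CC(=O)O)[C@@H](C(C)(C)C(=O)O)CC[C@]4(C)O3)[C@@H](C(C)(C)C(=O)O)CC[C@]2(C)O1 | target

## Step count and least certain steps

Total: 26 steps. Longest linear sequence: 25 steps (steps 1 to 23, then 25 and 26); step 24 is the one-step side branch from 27.

**Step 12 (key step, proposed new method).** The most likely failure is loss of the C8 cation by proton elimination, or cleavage of the tert-butyl ester by the Lewis acid, before the lactone closes. A further risk is collapse of the zwitterion to a cyclobutane when the chair is not well organised. The reason is that three carbonyl groups compete for the aluminium reagent and the cation is tertiary and long-lived. Fallback, from 19 back to 20, in two known operations: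
- Me2AlCl in CH2Cl2 at −78 °C is used to run the cyclisation as a Lewis-acid conjugate-ene reaction that ends by proton loss. It should give the ring B olefin aldehyde with the C7=C8 double bond F1, together with its exocyclic C8-methylene isomer F2.
- CF3CO2H in CH2Cl2 at 0 °C then protonates either olefin to the same C8 cation, which the tert-butyl ester captures with loss of 2-methylpropene. Since the axial C11 tether can reach only the equatorial site of C8, this acid lactonisation should return 20 with the same configuration.

**Step 9.** The likely failure is a poor branched-to-linear ratio or poor facial selectivity, because the nucleophile is fully substituted and the carbonate is purely aliphatic; the sense of induction is also assumed. Fallback, from 10 back to 16, by chirality transfer: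
- olefination of 10 with dimethyl (2-oxopropyl)phosphonate gives the E-enone F3;
- Corey–Bakshi–Shibata reduction with the (S)-oxazaborolidine gives the (R)-allylic alcohol F4;
- isobutyryl chloride and pyridine give the isobutyrate F5;
- Ireland–Claisen rearrangement (LiN(iPr)2, Me3SiCl, THF, −78 °C → reflux) through a chair with the carbinol methyl equatorial transfers the configuration to C5 and gives the (S)-acid with an E-propenyl group F6;
- Me3SiCHN2 gives its methyl ester F7;
- ethenolysis (second-generation Hoveyda–Grubbs catalyst, ethylene, CH2Cl2) trims propenyl to vinyl and gives 16.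

**Step 11.** The likely failure is enolisation of the hindered methyl ketone by the lithiated imine instead of addition, so that 17 is returned, with a small risk of epimerisation at C5 on long exposure to base. Fallback, from 17 back to 19: HC≡CMgBr with CeCl3 (THF, −78 °C) adds to the ketone and gives the tertiary propargylic alcohol F8, and a Meyer–Schuster rearrangement (Ph3PAuNTf2 cat., wet CH2Cl2) turns it into the E-enal 19.

**Step 16.** The likely failure is consumption of AlMe3 by the acid and the C3 ester, leading to incomplete carbometalation or methyl transfer to the ester, or sluggish capture of the alkenylalane by formaldehyde. Fallback, from 21 back to 25: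
- MeLi (3 equiv, THF, −78 °C) adds once to the lactone of the lithium carboxylate and gives the hydroxy methyl ketone F9;
- olefination with 11 (NaH in excess, THF) gives the E-enoate F10, a minor Z isomer being removed by chromatography;
- iBu2AlH at −78 °C reduces the conjugated ester to 25 while C2 is protected as its carboxylate.

**Step 24.** The likely failure is a ring closure that drifts towards an ionised pathway, with loss of stereospecificity at C13′, or that is outrun by rearrangement of the epoxide. The cause is that a tertiary alcohol must attack a tertiary carbon while a 1,3-diaxial contact develops across the ring oxygen. Fallback, from 34 (isolated after the epoxidation) back to 35: the epoxide is opened at C13 by water with inversion (HClO4 cat., THF/H2O, 0 °C) to the tetraol F11, and ring C is then closed from the other side by ionising the C8 tertiary alcohol (TsOH cat., MeNO2, 0 °C), the C13 hydroxyl capturing the C8 cation. The β-hydroxyl slows ionisation at C13, and the axial tether allows only the cis fusion.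

## Further compounds

F1 | step 12 | tert-butyl 3-[(1S,5S,6S)-ring B olefin: 6-(2-oxoethyl)-5-(1-methoxy-2-methyl-1-oxopropan-2-yl)-2,6-dimethylcyclohex-2-en-1-yl]propanoate (C7=C8 olefin; C5, C9, C10 as in 20) | CC(C)(C)OC(=O)CC[C@@H]1[C@](C)(CC=O)[C@@H](C(C)(C)C(=O)OC)CC=C1C
F2 | step 12 | exocyclic C8-methylene isomer of F1 | CC(C)(C)OC(=O)CC[C@@H]1[C@](C)(CC=O)[C@@H](C(C)(C)C(=O)OC)CCC1=C
F3 | step 9 | tert-butyl (4Z,8E)-5-methyl-10-oxoundeca-4,8-dienoate | CC(=O)/C=C/CC/C(C)=C\CCC(=O)OC(C)(C)C
F4 | step 9 | tert-butyl (4Z,8E,10R)-10-hydroxy-5-methylundeca-4,8-dienoate | C[C@@H](O)/C=C/CC/C(C)=C\CCC(=O)OC(C)(C)C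
F5 | step 9 | isobutyrate of F4 | CC(C)C(=O)O[C@H](C)/C=C/CC/C(C)=C\CCC(=O)OC(C)(C)C
F6 | step 9 | (3S,6Z)-10-tert-butoxy-2,2,6-trimethyl-10-oxo-3-[(1E)-prop-1-en-1-yl]dec-6-enoic acid | C/C=C/[C@@H](C(C)(C)C(=O)O)CC/C(C)=C\CCC(=O)OC(C)(C)C
F7 | step 9 | methyl ester of F6 | C/C=C/[C@@H](C(C)(C)C(=O)OC)CC/C(C)=C\CCC(=O)OC(C)(C)C
F8 | step 11 | 10-tert-butyl 1-methyl (3R,6Z)-3-(2-hydroxybut-3-yn-2-yl)-2,2,6-trimethyldec-6-enedioate (carbinol epimers) | C#CC(C)(O)[C@@H](C(C)(C)C(=O)OC)CC/C(C)=C\CCC(=O)OC(C)(C)C
F9 | step 16 | 2-[3-hydroxy-6-(1-methoxy-2-methyl-1-oxopropan-2-yl)-1,3-dimethyl-2-(3-oxobutyl)cyclohexyl]acetic acid | CC(=O)CC[C@@H]1[C@](C)(CC(=O)O)[C@@H](C(C)(C)C(=O)OC)CC[C@]1(C)O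
F10 | step 16 | ethyl (E)-enoate from F9 (C13=C14, ester at C15) | CCOC(=O)/C=C(\C)CC[C@@H]1[C@](C)(CC(=O)O)[C@@H](C(C)(C)C(=O)OC)CC[C@]1(C)O
F11 | step 24 | (13S,14R)-8,13,14,15-tetraol diallyl ester | OC[C@@H](O)[C@@](C)(O)CC[C@@H]1[C@](C)(CC(=O)OCC=C)[C@@H](C(C)(C)C(=O)OCC=C)CC[C@]1(C)O
A1 | alternative 1 | ring A 2,3-diketone of the vinyl half | C=C[C@@]1(C)CC[C@@H]2[C@]3(C)CC(=O)C(=O)C(C)(C)[C@H]3CC[C@]2(C)O1
A2 | alternative 1 | seven-membered 2,3-seco-anhydride of the vinyl half (identical with 33) | C=C[C@@]1(C)CC[C@@H]2[C@]3(C)CC(=O)OC(=O)C(C)(C)[C@H]3CC[C@]2(C)O1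
A3 | alternative 2 | E-enal dienophile carrying the C11 to C15 chain | O=C/C(CC(=O)OC)=C/CC[C@](C)(O[Si](CC)(CC)CC)[C@H]1COC(C)(C)O1
A4 | alternative 2 | trans-1-methoxy-3-trimethylsiloxy-1,3-butadiene | CO/C=C/C(=C)O[Si](C)(C)C
A5 | alternative 2 | ring B enone with C9 and C10 set, formyl as latent C10 methyl | O=C1C=C[C@@](C=O)(CC(=O)OC)[C@@H](CC[C@](C)(O[Si](CC)(CC)CC)[C@H]2COC(C)(C)O2)C1
A6 | alternative 3 | C10 diazoketone of the vinyl half, C3 allyl ester | C=C[C@@]1(C)CC[C@@H]2[C@](C)(C(=O)C=[N+]=[N-])[C@@H](C(C)(C)C(=O)OCC=C)CC[C@]2(C)O1
A7 | alternative 3 | triallyl ester of the target | C=C[C@@]1(C)CC[C@@H]2[C@](C)(CC(=O)OC[C@@H](O)[C@]3(C)CC[C@@H]4[C@](C)(CC(=O)OCC=C)[C@@H](C(C)(C)C(=O)OCC=C)CC[C@]4(C)O3)[C@@H](C(C)(C)C(=O)OCC=C)CC[C@]2(C)O1
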